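**Plan**

1. Cuts: (i) C2′–C3′, the CH2–CH2 bond of the nonenyl chain two and three carbons out from oxepane C2 (alkyl–alkyl Negishi coupling); (ii) O1–C2 of the oxepane (7-endo opening of a 2-methyl-2-vinyl epoxide by the C7 hydroxyl); (iii) the C2=C3 and C2–vinyl bonds of the open-chain diene (cross-metathesis, Wittig) and C5–C6 (carbomagnesiation of but-2-yne-1,4-diol); (iv) C4′–C5′ of the side chain (aldol).
2. Forward: the exocyclic alkene is made first, the chain is grown to a 1,3-diene, mono-epoxidised and closed to the oxepane (the only ring); its vinyl group becomes a 2-bromoethyl arm; the side chain is built separately and coupled; desilylation and one selective acetylation finish.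
3. Stereochemistry: C2/C3 from a Shi epoxidation (reagent control) with inversion at C2 in the ring closure; 6E from anti-carbomagnesiation; C4′/C5′ from an Evans syn-aldol.
4. Feature that allows the key event: the bond lies in the unbranched C1′–C3′ tether; C2′ and C3′ are both primary and their nearest oxygens (O1 on C2, O on C5′) are γ, so neither metal alkyl can lose an alkoxide; C3′ sits 1,5 to the C7′=C8′ alkene, so it must be the two-electron zinc partner and C2′ the electrophile.

Key step: step 15

Remark: the target is read as (2S,3R,6E) on the oxepane (O1, C2 quaternary, C3 acetoxy, C6 alkylidene) and (4R,5R) in the C1′–C9′ chain on C2; but-3-enylmagnesium bromide solution and the D-fructose-derived epoxidation ketone are taken as purchasable.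

**Route**

Step 1
Reactants: 1 but-2-yne-1,4-diol; 2 but-3-en-1-ylmagnesium bromide
Product: 4 (2E)-2-(but-3-en-1-yl)but-2-ene-1,4-diol, via alkenylmagnesium chelate 3 (not isolated)
Conditions: 2 (4 equiv), CuI (10 mol %), THF, 0 °C → rt; aq NH4Cl
Reagents that add atoms: none
Why: Copper-catalysed anti-carbomagnesiation of a propargylic alkoxide puts the alkyl group on one alkyne carbon while magnesium is held on the other in a five-membered O–Mg–C chelate, so protonation should leave the butenyl chain cis to the CH2OH on the CH= carbon, the geometry of the future exocyclic (E)-alkene.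

Step 2
Reactants: 4 butenyl butenediol; 5 methacrolein
Product: 6 (2E,6E)-8-hydroxy-6-(hydroxymethyl)-2-methylocta-2,6-dienal
Conditions: 5 (excess), Hoveyda–Grubbs II catalyst (5 mol %), CH2Cl2, 40 °C
Reagents that add atoms: none
Why: Olefin cross-metathesis of a terminal alkene with an α-substituted acrolein should give the thermodynamically preferred (E)-2-methyl enal, while the trisubstituted alkene between the two CH2OH groups is too hindered to enter the cycle.

Step 3
Reactants: 6 dienal diol
Product: 7 (2E)-2-[(3E)-4-methylhexa-3,5-dien-1-yl]but-2-ene-1,4-diol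
Conditions: Ph3PCH3Br, KHMDS (excess ylide), THF, −78 → 0 °C
Reagents that add atoms: methyltriphenylphosphonium bromide C[P+](c1ccccc1)(c1ccccc1)c1ccccc1.[Br-]
Why: Wittig methylenation of the enal at low temperature (fast enough to outrun conjugate addition of the alkoxides) should give the (E)-1,3-diene without touching either alkene geometry.

Step 4
Reactants: 7 diene diol
Product: 8 (2E)-2-{2-[(2R,3R)-3-ethenyl-3-methyloxiran-2-yl]ethyl}but-2-ene-1,4-diol
Conditions: D-fructose-derived ketone (30 mol %), Oxone, K2CO3, Bu4NHSO4, MeCN–DMM/aq borate–EDTA buffer (pH 10.5), 0 °C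
Reagents that add atoms: potassium peroxymonosulfate (Oxone) [K+].[O-]S(=O)(=O)OO
Why: Shi asymmetric epoxidation: the chiral dioxirane should attack the electron-rich trisubstituted alkene of the diene through the spiro transition state to give the (R,R)-epoxide, whereas the vinyl group and the alkene deactivated by two allylic oxygens react much more slowly.

Step 5
Reactants: 8 hydroxy vinyl epoxide
Product: 9 (2S,3R,6E)-2-ethenyl-6-(2-hydroxyethylidene)-2-methyloxepan-3-ol
Conditions: CSA (10 mol %), CH2Cl2, −40 → 0 °C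
Reagents that add atoms: none
Why: Acid-catalysed 7-endo hydroxy-epoxide opening: the CH2OH geminal to the chain attacks the epoxide carbon activated by both methyl and vinyl groups with inversion, and the CH–O carbon keeps its configuration, which should set (2S,3R) and outpace 6-exo closure.

Step 6
Reactants: 9 oxepane diol
Product: 10 (2S,3R,6E)-6-(2-{[tert-butyl(dimethyl)silyl]oxy}ethylidene)-2-ethenyl-2-methyloxepan-3-ol
Conditions: TBSCl (1.05 equiv), imidazole, CH2Cl2, −20 °C
Reagents that add atoms: tert-butyldimethylsilyl chloride CC(C)(C)[Si](C)(C)Cl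
Why: Silylation should be selective for the primary allylic hydroxyl over the secondary hydroxyl next to the quaternary carbon (steric differentiation).

Step 7
Reactants: 10 mono-silyl ether
Product: 11 (2S,3R,6E)-6-(2-{[tert-butyl(dimethyl)silyl]oxy}ethylidene)-2-ethenyl-2-methyloxepan-3-yl acetate
Conditions: Ac2O, pyridine, DMAP (cat.), CH2Cl2, rt
Reagents that add atoms: acetic anhydride CC(=O)OC(C)=O
Why: DMAP-catalysed acylation installs the ring acetate of the target now, because the later steps tolerate a secondary ester.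

Step 8
Reactants: 11 vinyl oxepane acetate
Product: 13 (2S,3R,6E)-6-(2-{[tert-butyl(dimethyl)silyl]oxy}ethylidene)-2-(2-hydroxyethyl)-2-methyloxepan-3-yl acetate, via alkylborane 12 (not isolated)
Conditions: 9-BBN, THF, 0 °C → rt; then 30% H2O2, aq NaOAc, 0 °C → rt
Reagents that add atoms: 9-borabicyclo[3.3.1]nonane B1C2CCCC1CCC2 (boron stays only in 12); hydrogen peroxide OO
Why: Anti-Markovnikov hydroboration by 9-BBN should touch only the monosubstituted vinyl group (the trisubstituted alkene is inert), and buffered peroxide oxidation should spare the acetate.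

Step 9
Reactants: 13 primary alcohol
Product: 14 (2S,3R,6E)-2-(2-bromoethyl)-6-(2-{[tert-butyl(dimethyl)silyl]oxy}ethylidene)-2-methyloxepan-3-yl acetate
Conditions: CBr4, PPh3, CH2Cl2, 0 °C
Reagents that add atoms: carbon tetrabromide BrC(Br)(Br)Br
Why: Appel bromination converts the primary alcohol under neutral conditions that leave silyl ether, acetate and alkenes alone.

Step 10
Reactants: 15 4-methylpent-3-en-1-ol
Product: 16 4-methylpent-3-enal
Conditions: Dess–Martin periodinane, NaHCO3, CH2Cl2, 0 °C → rt; used at once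
Reagents that add atoms: none
Why: Dess–Martin oxidation under buffered, non-basic conditions should give the β,γ-unsaturated aldehyde without isomerisation to the conjugated enal.

Step 11
Reactants: 16 4-methylpent-3-enal; 17 (4S)-4-benzyl-3-propanoyl-1,3-oxazolidin-2-one
Product: 19 (4S)-4-benzyl-3-[(2S,3R)-3-hydroxy-2,6-dimethylhept-5-enoyl]-1,3-oxazolidin-2-one, via boron enolate 18 (not isolated)
Conditions: 17, Bu2BOTf, i-Pr2NEt, CH2Cl2, −78 → 0 °C; 16, −78 → 0 °C; pH 7 buffer, MeOH, 30% H2O2
Reagents that add atoms: dibutylboron triflate CCCCB(CCCC)OS(=O)(=O)C(F)(F)F (boron stays only in 18)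
Why: Evans syn-aldol: the (Z)-boron enolate reacts through a closed chair transition state on the face away from the benzyl group, which should set (2S,3R), the syn methyl/hydroxyl pair of the target.

Step 12
Reactants: 19 aldol adduct
Product: 20 (4S)-4-benzyl-3-[(2S,3R)-3-{[tert-butyl(dimethyl)silyl]oxy}-2,6-dimethylhept-5-enoyl]-1,3-oxazolidin-2-one
Conditions: TBSOTf, 2,6-lutidine, CH2Cl2, −78 → 0 °C
Reagents that add atoms: tert-butyldimethylsilyl triflate CC(C)(C)[Si](C)(C)OS(=O)(=O)C(F)(F)F
Why: Silyl triflate with a hindered base protects the secondary hydroxyl and blocks retro-aldol cleavage in the next step.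

Step 13
Reactants: 20 silylated imide
Product: 21 (2R,3R)-3-{[tert-butyl(dimethyl)silyl]oxy}-2,6-dimethylhept-5-en-1-ol
Conditions: LiBH4, MeOH (1 equiv), THF, 0 °C
Reagents that add atoms: none
Why: Reductive cleavage of the imide at the exocyclic carbonyl gives the primary alcohol and returns the auxiliary without enolising the α-stereocentre.

Step 14
Reactants: 21 primary alcohol
Product: 22 tert-butyl{[(2S,3R)-1-iodo-2,6-dimethylhept-5-en-3-yl]oxy}dimethylsilane
Conditions: I2, PPh3, imidazole, CH2Cl2, 0 °C → rt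
Reagents that add atoms: iodine II
Why: Appel-type iodination is an SN2 displacement at the primary carbon and leaves both stereocentres untouched.

Step 15
Reactants: 22 side-chain iodide; 14 oxepane bromide
Product: 25 (2S,3R,6E)-6-(2-{[tert-butyl(dimethyl)silyl]oxy}ethylidene)-2-[(4R,5R)-5-{[tert-butyl(dimethyl)silyl]oxy}-4,8-dimethylnon-7-en-1-yl]-2-methyloxepan-3-yl acetate, via alkyllithium 23 (not isolated), via alkylzinc bromide 24 (not isolated)
Conditions: 22 (1.5 equiv), t-BuLi (2 equiv per iodide), Et2O, −78 °C; ZnBr2 (THF), −78 → 0 °C; then 14, Pd-PEPPSI-IPr (4 mol %), LiBr, THF/NMP (2:1), rt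
Reagents that add atoms: tert-butyllithium [Li]C(C)(C)C (lithium only in 23); zinc bromide Br[Zn]Br (zinc and bromide only in 24)
Why: Iodine–lithium exchange at −78 °C (too cold for anionic cyclisation or silyl migration) and capture by ZnBr2 give the primary alkylzinc bromide, then Pd(0)–NHC inserts into the unhindered primary C–Br bond of 14 by an SN2-type oxidative addition, the alkyl group passes from zinc to palladium, and C(sp3)–C(sp3) reductive elimination forms the CH2–CH2 bond. The closest known reaction type is the Pd–NHC-catalysed alkyl–alkyl Negishi coupling of primary alkyl bromides with primary alkylzinc halides in THF/NMP with a lithium halide. No ring is closed and no stereocentre is formed; the four existing stereocentres are spectators because neither coupling carbon is stereogenic and the centre β to zinc cannot enolise. The step needs reductive elimination to beat β-hydride elimination (the bulky IPr ligand and two primary partners should secure this) and oxidative addition at C–Br to beat ionisation of allylic C–O bonds (the allylic oxygen is carried as a silyl ether and the only ester is a secondary acetate that the zinc reagent does not attack). The polarity is dictated by the substrate: a radical at the side-chain carbon would sit 1,5 to the prenyl alkene and cyclise 5-exo, so that carbon is kept as the two-electron zinc nucleophile and the ring arm is the electrophile. The nearest heteroatoms are γ to both reacting carbons, so β-alkoxide elimination cannot occur.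

Step 16
Reactants: 25 coupled bis-silyl ether
Product: 26 (2S,3R,6E)-6-(2-hydroxyethylidene)-2-[(4R,5R)-5-hydroxy-4,8-dimethylnon-7-en-1-yl]-2-methyloxepan-3-yl acetate
Conditions: HF·pyridine, pyridine, THF, 0 °C → rt
Reagents that add atoms: none
Why: Buffered fluoride desilylation should cleave both silyl ethers while the acetate, which basic fluoride could hydrolyse or migrate, survives.

Step 17
Reactants: 26 diol monoacetate
Product: 27 (2S,3R,6E)-6-(2-acetoxyethylidene)-2-[(4R,5R)-5-hydroxy-4,8-dimethylnon-7-en-1-yl]-2-methyloxepan-3-yl acetate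
Conditions: AcCl (1.1 equiv), 2,4,6-collidine, CH2Cl2, −78 °C
Reagents that add atoms: acetyl chloride CC(=O)Cl
Why: Kinetically controlled acylation should take the unhindered primary allylic hydroxyl far faster than the secondary hydroxyl flanked by a methyl-branched carbon, leaving the side-chain alcohol free as in the target.

**Compound list**

1 | but-2-yne-1,4-diol | OCC#CCO | starting material
2 | but-3-en-1-ylmagnesium bromide | C=CCC[Mg]Br | starting material
3 | chelated alkenylmagnesium alkoxide (five-membered C–Mg–O ring, Mg trans to the butenyl group) | C=CCCC1=C(CO[Mg]Br)[Mg]OC1 | intermediate (not isolated)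
4 | (2E)-2-(but-3-en-1-yl)but-2-ene-1,4-diol | C=CCC/C(CO)=C\CO | intermediate
5 | methacrolein (2-methylprop-2-enal) | C=C(C)C=O | starting material
6 | (2E,6E)-8-hydroxy-6-(hydroxymethyl)-2-methylocta-2,6-dienal | O=C/C(C)=C/CC/C(CO)=C\CO | intermediate
7 | (2E)-2-[(3E)-4-methylhexa-3,5-dien-1-yl]but-2-ene-1,4-diol | C=C/C(C)=C/CC/C(CO)=C\CO | intermediate
8 | (2E)-2-{2-[(2R,3R)-3-ethenyl-3-methyloxiran-2-yl]ethyl}but-2-ene-1,4-diol | C=C[C@@]1(C)O[C@@H]1CC/C(CO)=C\CO | intermediate
9 | (2S,3R,6E)-2-ethenyl-6-(2-hydroxyethylidene)-2-methyloxepan-3-ol | OC/C=C1\CC[C@@H](O)[C@](C)(C=C)OC1 | intermediate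
10 | (2S,3R,6E)-6-(2-{[tert-butyl(dimethyl)silyl]oxy}ethylidene)-2-ethenyl-2-methyloxepan-3-ol | CC(C)(C)[Si](C)(C)OC/C=C1\CC[C@@H](O)[C@](C)(C=C)OC1 | intermediate
11 | (2S,3R,6E)-6-(2-{[tert-butyl(dimethyl)silyl]oxy}ethylidene)-2-ethenyl-2-methyloxepan-3-yl acetate | CC(C)(C)[Si](C)(C)OC/C=C1\CC[C@@H](OC(C)=O)[C@](C)(C=C)OC1 | intermediate
12 | B-alkyl-9-BBN adduct of 11 (boron on the terminal carbon of the former vinyl group) | CC(C)(C)[Si](C)(C)OC/C=C1\CC[C@@H](OC(C)=O)[C@](C)(CCB2C3CCCC2CCC3)OC1 | intermediate (not isolated)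
13 | (2S,3R,6E)-6-(2-{[tert-butyl(dimethyl)silyl]oxy}ethylidene)-2-(2-hydroxyethyl)-2-methyloxepan-3-yl acetate | CC(C)(C)[Si](C)(C)OC/C=C1\CC[C@@H](OC(C)=O)[C@](C)(CCO)OC1 | intermediate
14 | (2S,3R,6E)-2-(2-bromoethyl)-6-(2-{[tert-butyl(dimethyl)silyl]oxy}ethylidene)-2-methyloxepan-3-yl acetate | CC(C)(C)[Si](C)(C)OC/C=C1\CC[C@@H](OC(C)=O)[C@](C)(CCBr)OC1 | intermediate
15 | 4-methylpent-3-en-1-ol | CC(C)=CCCO | starting material
16 | 4-methylpent-3-enal | CC(C)=CCC=O | intermediate
17 | (4S)-4-benzyl-3-propanoyl-1,3-oxazolidin-2-one | CCC(=O)N1[C@@H](Cc2ccccc2)COC1=O | starting material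
18 | (Z)-dibutylboron enolate of 17 | C/C=C(\OB(CCCC)CCCC)N1[C@@H](Cc2ccccc2)COC1=O | intermediate (not isolated)
19 | (4S)-4-benzyl-3-[(2S,3R)-3-hydroxy-2,6-dimethylhept-5-enoyl]-1,3-oxazolidin-2-one | O=C([C@@H](C)[C@H](O)CC=C(C)C)N1[C@@H](Cc2ccccc2)COC1=O | intermediate
20 | (4S)-4-benzyl-3-[(2S,3R)-3-{[tert-butyl(dimethyl)silyl]oxy}-2,6-dimethylhept-5-enoyl]-1,3-oxazolidin-2-one | O=C([C@@H](C)[C@H](O[Si](C)(C)C(C)(C)C)CC=C(C)C)N1[C@@H](Cc2ccccc2)COC1=O | intermediate
21 | (2R,3R)-3-{[tert-butyl(dimethyl)silyl]oxy}-2,6-dimethylhept-5-en-1-ol | OC[C@@H](C)[C@H](O[Si](C)(C)C(C)(C)C)CC=C(C)C | intermediate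
22 | tert-butyl{[(2S,3R)-1-iodo-2,6-dimethylhept-5-en-3-yl]oxy}dimethylsilane | IC[C@@H](C)[C@H](O[Si](C)(C)C(C)(C)C)CC=C(C)C | intermediate
23 | primary alkyllithium from 22 (Li in place of I) | [Li]C[C@@H](C)[C@H](O[Si](C)(C)C(C)(C)C)CC=C(C)C | intermediate (not isolated)
24 | primary alkylzinc bromide from 23 | Br[Zn]C[C@@H](C)[C@H](O[Si](C)(C)C(C)(C)C)CC=C(C)C | intermediate (not isolated)
25 | (2S,3R,6E)-6-(2-{[tert-butyl(dimethyl)silyl]oxy}ethylidene)-2-[(4R,5R)-5-{[tert-butyl(dimethyl)silyl]oxy}-4,8-dimethylnon-7-en-1-yl]-2-methyloxepan-3-yl acetate | CC(C)(C)[Si](C)(C)OC/C=C1\CC[C@@H](OC(C)=O)[C@](C)(CCC[C@@H](C)[C@H](O[Si](C)(C)C(C)(C)C)CC=C(C)C)OC1 | intermediate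
26 | (2S,3R,6E)-6-(2-hydroxyethylidene)-2-[(4R,5R)-5-hydroxy-4,8-dimethylnon-7-en-1-yl]-2-methyloxepan-3-yl acetate | OC/C=C1\CC[C@@H](OC(C)=O)[C@](C)(CCC[C@@H](C)[C@H](O)CC=C(C)C)OC1 | intermediate
27 | (2S,3R,6E)-6-(2-acetoxyethylidene)-2-[(4R,5R)-5-hydroxy-4,8-dimethylnon-7-en-1-yl]-2-methyloxepan-3-yl acetate | CC(=O)OC/C=C1\CC[C@@H](OC(C)=O)[C@](C)(CCC[C@@H](C)[C@H](O)CC=C(C)C)OC1 | target

**Totals and risks**

Total step count: 17. Longest linear sequence: 12 (steps 1–9, 15, 16, 17).

Step 15 (key coupling). Transmetalation of the β-branched alkylzinc may be slower than β-hydride elimination from the alkylpalladium, or the γ-silyloxy alkyllithium may undergo oxygen-to-carbon silyl migration before zinc capture, so that the bromide is consumed without coupling. The fallback makes the same bond as an alkene and then saturates it; it sets out from 14 and 21 and comes back at 25. Heating 14 with PPh3 (MeCN, 80 °C) gives the phosphonium bromide F1. Dess–Martin oxidation of 21 gives the aldehyde (2S,3R)-3-silyloxy-2,6-dimethylhept-5-enal F2. The ylide of F1 (NaHMDS, THF, −78 °C) and F2 should give the (Z)-alkene F3 by a Wittig reaction. Diimide (TsNHNH2, NaOAc, DME–H2O, 85 °C) should then reduce only the 1,2-disubstituted alkene and leave the two trisubstituted ones, giving 25.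

Step 4 (epoxidation). Epoxidation may also occur at the alkene flanked by the two free hydroxymethyl groups, or facial selectivity may be poor on the unprotected diol. The fallback is a hydroxyl-directed epoxidation; it sets out from 6 and comes back at 8. Bis-silylation of 6 (TBSCl, imidazole) gives the enal F4, and Luche reduction (NaBH4, CeCl3, MeOH) gives the allylic alcohol F5. Sharpless asymmetric epoxidation with D-(−)-diisopropyl tartrate (Ti(OiPr)4, t-BuOOH, 4 Å MS, −20 °C) should give the (2R,3R)-epoxy alcohol F6. Parikh–Doering oxidation gives the epoxy aldehyde F7, and Wittig methylenation gives the bis-silylated vinyl epoxide F8. Bu4NF (THF, 0 °C) removes both silyl groups to give 8.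

Step 1 (carbomagnesiation). A non-allylic alkyl Grignard reagent may add sluggishly, so that simple deprotonation, or elimination from the β-oxido alkenylmagnesium to an allene, takes over. The fallback is hydroalumination followed by cross-coupling; it sets out from 1 and comes back at 4. Mono-silylation of 1 (NaH, TBSCl, THF) gives the propargylic alcohol F9. Red-Al then I2 (THF, −78 °C) should give the (Z)-iodide F10 by alkoxide-directed trans-hydroalumination. Negishi coupling of F10 with but-3-enylzinc bromide (from 2 and ZnBr2; Pd(PPh3)4, THF) should replace iodine with retention to give the mono-silylated diol F11. Bu4NF then gives 4.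

**Further compounds**

F1 | step 15 | {2-[(2S,3R,6E)-3-acetoxy-6-(2-{[tert-butyl(dimethyl)silyl]oxy}ethylidene)-2-methyloxepan-2-yl]ethyl}triphenylphosphonium bromide | CC(C)(C)[Si](C)(C)OC/C=C1\CC[C@@H](OC(C)=O)[C@](C)(CC[P+](c2ccccc2)(c2ccccc2)c2ccccc2)OC1.[Br-]
F2 | step 15 | (2S,3R)-3-{[tert-butyl(dimethyl)silyl]oxy}-2,6-dimethylhept-5-enal | O=C[C@@H](C)[C@H](O[Si](C)(C)C(C)(C)C)CC=C(C)C
F3 | step 15 | (2S,3R,6E)-6-(2-{[tert-butyl(dimethyl)silyl]oxy}ethylidene)-2-[(2Z,4R,5R)-5-{[tert-butyl(dimethyl)silyl]oxy}-4,8-dimethylnona-2,7-dien-1-yl]-2-methyloxepan-3-yl acetate | CC(C)(C)[Si](C)(C)OC/C=C1\CC[C@@H](OC(C)=O)[C@](C)(C/C=C\[C@@H](C)[C@H](O[Si](C)(C)C(C)(C)C)CC=C(C)C)OC1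
F4 | step 4 | (2E,6E)-8-{[tert-butyl(dimethyl)silyl]oxy}-6-({[tert-butyl(dimethyl)silyl]oxy}methyl)-2-methylocta-2,6-dienal | O=C/C(C)=C/CC/C(CO[Si](C)(C)C(C)(C)C)=C\CO[Si](C)(C)C(C)(C)C
F5 | step 4 | (2E,6E)-8-{[tert-butyl(dimethyl)silyl]oxy}-6-({[tert-butyl(dimethyl)silyl]oxy}methyl)-2-methylocta-2,6-dien-1-ol | OC/C(C)=C/CC/C(CO[Si](C)(C)C(C)(C)C)=C\CO[Si](C)(C)C(C)(C)C
F6 | step 4 | [(2R,3R)-3-{(3E)-5-{[tert-butyl(dimethyl)silyl]oxy}-3-({[tert-butyl(dimethyl)silyl]oxy}methyl)pent-3-en-1-yl}-2-methyloxiran-2-yl]methanol | OC[C@@]1(C)O[C@@H]1CC/C(CO[Si](C)(C)C(C)(C)C)=C\CO[Si](C)(C)C(C)(C)C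
F7 | step 4 | (2S,3R)-3-{(3E)-5-{[tert-butyl(dimethyl)silyl]oxy}-3-({[tert-butyl(dimethyl)silyl]oxy}methyl)pent-3-en-1-yl}-2-methyloxirane-2-carbaldehyde | O=C[C@@]1(C)O[C@@H]1CC/C(CO[Si](C)(C)C(C)(C)C)=C\CO[Si](C)(C)C(C)(C)C
F8 | step 4 | (2R,3R)-3-{(3E)-5-{[tert-butyl(dimethyl)silyl]oxy}-3-({[tert-butyl(dimethyl)silyl]oxy}methyl)pent-3-en-1-yl}-2-ethenyl-2-methyloxirane | C=C[C@@]1(C)O[C@@H]1CC/C(CO[Si](C)(C)C(C)(C)C)=C\CO[Si](C)(C)C(C)(C)C
F9 | step 1 | 4-{[tert-butyl(dimethyl)silyl]oxy}but-2-yn-1-ol | CC(C)(C)[Si](C)(C)OCC#CCO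
F10 | step 1 | (2Z)-4-{[tert-butyl(dimethyl)silyl]oxy}-3-iodobut-2-en-1-ol | OC/C=C(\I)CO[Si](C)(C)C(C)(C)C
F11 | step 1 | (2E)-3-({[tert-butyl(dimethyl)silyl]oxy}methyl)hepta-2,6-dien-1-ol | OC/C=C(\CCC=C)CO[Si](C)(C)C(C)(C)C
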